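## Structural features

The target is a 2,2-disubstituted oxirane (O1, C2, C3) whose quaternary carbon C2 is bonded to C1' of a 1,2,4-trisubstituted benzene ring and to an acetoxymethyl arm. The benzene ring carries a phenolic isobutyrate at C2', ortho to the oxirane, and an isobutyryloxymethyl group at C4', para to it. C2 is the only stereocentre (S; CIP order ring O > CH2OAc > ring CH2 > aryl), so there is no neighbouring centre to relay from and the configuration must come from a catalyst. The real difficulty is that C2 carries two CH2–O arms that differ only in what the oxygen is bonded to, so any intermediate in which the arms become equivalent or can exchange roles is achiral or racemises. The fragile groups are the tertiary benzylic oxirane, which ionises easily under acid because the ortho oxygen stabilises the cation, and the three esters, of which the aryl isobutyrate is the most easily transferred to a neighbouring alkoxide; a free phenoxide ortho to the oxirane is avoided for the same reasons. The plan uses the fact that C2–O1 is a tertiary benzylic C–O bond: if the future acetoxymethyl arm is carried as a vinyl group, C2 is also allylic, and this bond can be broken and re-formed on a π-allylpalladium complex under a chiral ligand while the vinyl group keeps the two arms distinct.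

## Logic of the disconnections

17 ⇒ 16: the two O–acyl bonds of the isobutyrates are cut (phenolic O–C(=O) and benzylic O–C(=O)). An aryl ester would not survive the organometallic and alkoxide steps, whereas hindered silyl ethers do, so one protecting group serves both arene oxygens throughout. The forward step must exchange silyl for acyl without leaving a phenoxide beside the oxirane, hence acylation in the same pot as the fluoride.

16 ⇒ 15: the acetate O–acyl bond is cut. The free primary hydroxyl is what alkene cleavage and reduction deliver, so nothing is added to the count. The forward step must be a base-buffered acylation with no acid near the oxirane.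

15 ⇒ 13 by way of 14: the hydroxymethyl carbon is traced back to the inner carbon of a vinyl group; in the forward sense the C=C bond is cleaved and the remaining carbonyl reduced. The vinyl group is the device that makes C2 allylic and keeps the arms different. The forward step must cleave the alkene without attacking the silylated arene or opening the oxirane.

13 ⇒ 11 by way of 12: the O1–C3 bond of the oxirane is cut to give a primary/tertiary 1,2-diol. The tertiary C–O bond, which carries the stereochemical information, is left alone. The forward step needs selective activation of the primary hydroxyl and ring closure by the tertiary oxygen, which retains configuration.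

11 ⇒ 10: the tertiary C2–O bond is cut. This is the only bond whose formation can be made enantioselective from a racemate, because ionisation of 10 gives a π-allyl complex that forgets the configuration of its precursor. The gain is that 10 can be racemic. The forward step needs attack of water at the substituted allyl terminus on one face.

10 ⇒ 9: the two C–O bonds to the carbonate carbon are cut (loss of CO2). The carbonate is the ionisable form of a vinyl oxirane and is made from it without any acid or base. The forward step needs CO2 capture to outrun isomerisation of the π-allyl alkoxide.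

9 ⇒ 6 + 7 by way of 8: the O–CH2 bond of the racemic oxirane and the C2–vinyl bond are cut. This reduces the quaternary carbon to a ketone carbonyl flanked by CH2Cl. The forward step needs 1,2-addition to outrun substitution at CH2Cl, followed by halohydrin closure.

6 ⇒ 3 + 4 by way of 5: the C1'–C(=O) bond is cut. The arene and the two-carbon unit are joined at the position fixed by the halogen of 3. The forward step needs an arylmetal ortho to a silyloxy group that does not suffer O-to-C silyl migration, hence magnesium and not lithium.

3 ⇒ 2 ⇒ 1: the two O–Si bonds are cut, then the benzylic alcohol is traced to the ester. Both are routine. The silyl group is chosen for the later steps, not for this one.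

## Other disconnections considered

Alternative 1: The cut removes C3 of the oxirane (the C2–C3 and O1–C3 bonds) and leads to the ketone 2-(4-methoxybenzyloxy)-1-[2-(tert-butyldimethylsilyloxy)-4-(tert-butyldimethylsilyloxymethyl)phenyl]ethan-1-one A1. Forward, dimethyloxosulfonium methylide A2 would add to the carbonyl of A1 under LaLi3(binaphthoxide)3 (trivalent lanthanum) with an achiral phosphine oxide additive, and the betaine would close to the S oxirane A3 (Corey–Chaykovsky reaction).
- In favour: ring and stereocentre arise in one step from a prochiral ketone, the arms are distinct from the start, and there is no racemate, tosylation or ozonolysis. From the aryl halide the count to 17 would be about eight steps against ten, so on step economy this is the better plan.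
- Against: this catalyst type separates the carbonyl faces best when one flank is a methyl group. In A1 the flanks are an ortho-substituted aryl group and a CH2O-ether arm of similar size, and the ether oxygen can also bind the lanthanum and lithium centres, so the facial bias is an open question.
- Comparison: the stereo-determining event is an irreversible addition to a carbonyl. In the chosen plan both enantiomers pass through an equilibrating π-allyl complex whose substitution pattern (aryl and CH2O on one terminus) fits the established substrate class. Oxidative removal of the 4-methoxybenzyl ether of A3 beside an acid-sensitive oxirane is a burden comparable to the ozonolysis (equal), and the late silyl-to-isobutyryl exchange is the same (equal).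

Alternative 2: The cut is the C1'–C2 bond between arene and quaternary carbon. Forward, [2-(triisopropylsilyloxy)-4-(triisopropylsilyloxymethyl)phenyl]boronic acid A4 would add to the ketone of ethyl 3-(4-methoxybenzyloxy)-2-oxopropanoate A5 under [RhCl(C2H4)2]2 (monovalent rhodium) and a chiral diene, by transmetalation and insertion of the C=O group into the aryl–rhodium bond, to give the tertiary alcohol A6 (R; the ester arm is the future C3).
- In favour: it is the most convergent plan. The three substituents on the new centre are at three different oxidation levels, a cleaner differentiation than vinyl versus hydroxymethyl, and no ozonolysis is needed; on these points it is better.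
- Against: the silyloxy group ortho to boron in A4 slows transmetalation and insertion and invites protodeboronation of an electron-rich boronic acid in the protic medium such additions need. The ketone of A5 lies between an ester and a CH2O-ether, so face selection rests on two-point binding of the keto ester.
- Comparison: A6 still needs ester reduction, primary sulfonylation and closure, ether cleavage, acetylation and the silyl-to-isobutyryl exchange, about ten steps in all (equal). The tertiary alkoxide beside the aryl silyl ether and the late exchange beside the oxirane are the same liabilities (equal). The chosen plan puts the bulky ortho substituent on the electrophile, where the catalyst only has to recognise an allyl face; here it sits on the nucleophile that must first reach the metal.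

Alternative 3: The cut, read backwards, rejoins C3 to the oxygen of the acetoxymethyl arm and gives the achiral oxetane 3-[2-(isobutyryloxy)-4-(isobutyryloxymethyl)phenyl]-3-(trimethylsilyloxy)oxetane A7, in which the two future arms are enantiotopic ring CH2–O bonds. Forward, bromotrimethylsilane A8, activated by a chiral squaramide hydrogen-bond donor, would open one of these bonds by bromide attack at CH2 to give bromide A9 (R). Its tertiary oxygen later displaces bromide to form the oxirane and its primary silyl ether becomes the acetate.
- In favour: it is the shortest plan, about eight steps. The esters are in place before the stereocentre exists, so no silyl-to-acyl exchange is needed beside the finished oxirane, which is better than the chosen plan. The substrate A7 is prochiral, so no racemate is made, and the stereocentre is not the carbon that undergoes substitution.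
- Against: the reagent A8 is a silyl halide and a latent source of strong acid acting next to a tertiary benzylic C–O centre, so ionisation at the ring carbon competes in principle with substitution at CH2 (tempered by the acyloxy ortho substituent). A fully substituted ring carbon with an ortho-substituted aryl group is a crowded site for the catalyst. The end game must close a bromohydrin derived from A9 with base while an aryl ester sits six atoms from the tertiary alkoxide, with acyl transfer and re-closure to the oxetane as competing paths.
- Comparison: better on step count and on the timing of the esters, equal in needing one catalytic asymmetric step on an ortho-substituted aryl substrate, and weaker in the tolerance of its key step and end game for the acid- and base-sensitive groups of this arene.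

Key step: step 6

Assumption: methyl 3-hydroxy-4-iodobenzoate 1 is taken as the commercial aryl halide; the iodide is preferred to the bromide because iodine–magnesium exchange is fast at −20 °C, whereas the electron-rich bromide would call for bromine–lithium exchange and so for an aryllithium prone to silyl migration.

Ar = 2-(triisopropylsilyloxy)-4-(triisopropylsilyloxymethyl)phenyl in all names below.

## Route

Step 1
Reactants: 1 methyl 3-hydroxy-4-iodobenzoate
Product: 2 5-(hydroxymethyl)-2-iodophenol (3-hydroxy-4-iodobenzyl alcohol)
Conditions: iBu2AlH (3.5 equiv), THF, −78 → 0 °C; aq. potassium sodium tartrate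
Reagents that add atoms: none
Why: Hydride reduction of the aryl ester gives the benzylic alcohol after one equivalent is spent on the phenol; the carbon–iodine bond is inert to iBu2AlH at this temperature.

Step 2
Reactants: 2 5-(hydroxymethyl)-2-iodophenol
Product: 3 1-iodo-2-(triisopropylsilyloxy)-4-(triisopropylsilyloxymethyl)benzene (Ar–I)
Conditions: iPr3SiCl (2.5 equiv), imidazole (5 equiv), DMF, 25 → 40 °C
Reagents that add atoms: triisopropylsilyl chloride, CC(C)[Si](Cl)(C(C)C)C(C)C
Why: Imidazole-promoted silylation covers both hydroxyls in one operation. Triisopropylsilyl is preferred to tert-butyldimethylsilyl on the phenol because it resists 1,3 O-to-C shift in the arylmetal of step 3 and 1,5 O-to-O shift to the tertiary alkoxides of steps 4 and 7.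

Step 3
Reactants: 3 Ar–I, 4 2-chloro-N-methoxy-N-methylacetamide
Product: 6 2-chloro-1-Ar-ethan-1-one, via arylmagnesium chloride 5 (not isolated)
Conditions: iPrMgCl·LiCl (1.05 equiv), THF, −20 °C; then 4 (1.3 equiv), −20 → 0 °C; aq. NH4Cl
Reagents that add atoms: isopropylmagnesium chloride–lithium chloride, CC(C)[Mg]Cl.[Li]Cl (magnesium and chlorine stay only in intermediate 5)
Why: Iodine–magnesium exchange gives 5, which as a magnesium species is not prone to retro-Brook silyl migration. Acylation of the N-methoxy-N-methylamide (Weinreb ketone synthesis) stops at the ketone because the chelated tetrahedral adduct survives until work-up.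

Step 4
Reactants: 6 2-chloro-1-Ar-ethan-1-one, 7 vinylmagnesium bromide
Product: 9 racemic 2-Ar-2-vinyloxirane, via chlorohydrin 8 (not isolated)
Conditions: 7 (1.3 equiv), THF, −78 °C; then KOtBu (1.4 equiv), −78 → 0 °C
Reagents that add atoms: none
Why: Grignard 1,2-addition to the activated α-chloro ketone at −78 °C outpaces substitution at CH2Cl, and the potassium alkoxide then closes the oxirane by 3-exo-tet displacement of chloride (halohydrin route). The product is racemic by design and is handled on triethylamine-deactivated silica.

Step 5
Reactants: 9 racemic 2-Ar-2-vinyloxirane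
Product: 10 racemic 4-Ar-4-vinyl-1,3-dioxolan-2-one
Conditions: CO2 (1 atm), Pd(PPh3)4 (2 mol %), THF, 0 → 25 °C
Reagents that add atoms: carbon dioxide, O=C=O
Why: Zerovalent palladium opens the vinyl oxirane to a π-allyl alkoxide that captures CO2, and the carbonate oxygen closes on the more substituted allyl terminus to give the five-membered cyclic carbonate (palladium-catalysed CO2 fixation on vinyl oxiranes). The neutral conditions spare both silyl ethers.

Step 6
Reactants: 10 racemic 4-Ar-4-vinyl-1,3-dioxolan-2-one
Product: 11 (2S)-2-Ar-but-3-ene-1,2-diol
Conditions: Pd2(dba)3·CHCl3 (2.5 mol %), binaphthol-derived phosphoramidite ligand (6 mol %, antipode chosen for S), Et3B (10 mol %), H2O (10 equiv), THF, 0 → 25 °C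
Reagents that add atoms: water, O
Why: Zerovalent palladium bearing the phosphoramidite ionises the allylic C–O bond of 10 with inversion and the carbonate loses CO2, leaving a zwitterionic π-allylpalladium complex with a pendant primary alkoxide. Because the allyl unit has an unsubstituted CH2 terminus, η3–η1–η3 isomerisation through the primary σ-complex exchanges the two allyl faces faster than water attacks, so both enantiomers of 10 converge on the diastereomeric complex favoured by the ligand (dynamic kinetic asymmetric transformation). Water, held at the alkoxide by hydrogen bonding or as the hydroxyborate formed with the catalytic Et3B, attacks the aryl-bearing terminus anti to palladium, forming the tertiary C–O bond, and proton transfer releases 11 and the catalyst. The closest known reaction type is the palladium-catalysed decarboxylative allylic substitution of 4-substituted 4-vinyl-1,3-dioxolan-2-ones with water and alcohols, an extension of Tsuji–Trost chemistry of vinyl oxiranes. No ring is closed. The single new stereocentre is set by the catalyst alone: the chiral pocket of the phosphoramidite decides which allyl face is presented to water, and the ligand antipode is chosen to give S. The step needs branched over linear attack and water over the internal alkoxide; the aryl group makes the substituted terminus the more electrophilic, the alkoxide delivers water to it, and collapse of the alkoxide onto the allyl unit would only regenerate a vinyl oxirane that re-enters the cycle. Neutral conditions at ambient temperature leave the silyl ethers and the tertiary allylic alcohol intact.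

Step 7
Reactants: 11 (2S)-2-Ar-but-3-ene-1,2-diol
Product: 13 (2S)-2-Ar-2-vinyloxirane, via primary tosylate 12 (not isolated)
Conditions: TsCl (1.05 equiv), Et3N (1.2 equiv), Bu2SnO (2 mol %), CH2Cl2, 0 → 25 °C; solvent changed to THF; KOtBu (2.3 equiv), 0 °C
Reagents that add atoms: 4-methylbenzenesulfonyl chloride, Cc1ccc(cc1)S(=O)(=O)Cl (the sulfonyl group stays only in intermediate 12)
Why: Stannylene catalysis by Bu2SnO directs sulfonylation to the primary hydroxyl of the 1,2-diol, and the tertiary alkoxide then displaces tosylate in a 3-exo-tet Williamson closure. The stereocentre is the nucleophilic partner, not the carbon attacked, so its configuration is retained.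

Step 8
Reactants: 13 (2S)-2-Ar-2-vinyloxirane
Product: 15 [(2R)-2-Ar-oxiran-2-yl]methanol, via epoxy aldehyde 14 (not isolated)
Conditions: O3, CH2Cl2–MeOH (3:1), NaHCO3, Sudan Red 7B indicator, −78 °C; then NaBH4, −78 → 0 °C
Reagents that add atoms: ozone, [O-][O+]=O
Why: Ozonolysis of the terminal alkene with in-flask borohydride reduction turns the vinyl group into CH2OH; the bicarbonate buffer protects the oxirane, and the alkene reacts far faster with ozone than the silylated arene. The quaternary α-carbon of 14 cannot epimerise, and a Payne shift of 15 is degenerate (inversion at C2 is offset by exchange of the two arms), so the change of descriptor from S to R reflects only the CIP ranking.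

Step 9
Reactants: 15 [(2R)-2-Ar-oxiran-2-yl]methanol
Product: 16 [(2S)-2-Ar-oxiran-2-yl]methyl acetate
Conditions: Ac2O, pyridine, DMAP (cat.), CH2Cl2, 0 °C
Reagents that add atoms: acetic anhydride, CC(=O)OC(C)=O
Why: DMAP-catalysed acylation of the only free hydroxyl under buffered basic conditions leaves the oxirane and silyl ethers untouched; the descriptor returns to S because CH2OAc outranks the ring CH2.

Step 10
Reactants: 16 [(2S)-2-Ar-oxiran-2-yl]methyl acetate
Product: 17 [(2S)-2-[2-(2-methylpropanoyloxy)-4-(2-methylpropanoyloxymethyl)phenyl]oxiran-2-yl]methyl acetate (target)
Conditions: (iPrCO)2O (6 equiv), Bu4NF (3 equiv, slow addition), THF, 0 → 25 °C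
Reagents that add atoms: 2-methylpropanoic anhydride, CC(C)C(=O)OC(=O)C(C)C
Why: Fluoride cleaves the aryl silyl ether first and the benzylic one more slowly, and each oxyanion is acylated by the anhydride as it forms (one-pot desilylative acylation), so no phenoxide persists beside the oxirane. The carboxylate by-product keeps the medium close to neutral.

## Compound list

1 | methyl 3-hydroxy-4-iodobenzoate | COC(=O)c1ccc(I)c(O)c1 | starting material
2 | 5-(hydroxymethyl)-2-iodophenol | OCc1ccc(I)c(O)c1 | intermediate
3 | 1-iodo-2-(triisopropylsilyloxy)-4-(triisopropylsilyloxymethyl)benzene | Ic1ccc(CO[Si](C(C)C)(C(C)C)C(C)C)cc1O[Si](C(C)C)(C(C)C)C(C)C | intermediate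
4 | 2-chloro-N-methoxy-N-methylacetamide | CON(C)C(=O)CCl | starting material
5 | [2-(triisopropylsilyloxy)-4-(triisopropylsilyloxymethyl)phenyl]magnesium chloride | Cl[Mg]c1ccc(CO[Si](C(C)C)(C(C)C)C(C)C)cc1O[Si](C(C)C)(C(C)C)C(C)C | intermediate
6 | 2-chloro-1-[2-(triisopropylsilyloxy)-4-(triisopropylsilyloxymethyl)phenyl]ethan-1-one | ClCC(=O)c1ccc(CO[Si](C(C)C)(C(C)C)C(C)C)cc1O[Si](C(C)C)(C(C)C)C(C)C | intermediate
7 | vinylmagnesium bromide | C=C[Mg]Br | starting material
8 | racemic 1-chloro-2-[2-(triisopropylsilyloxy)-4-(triisopropylsilyloxymethyl)phenyl]but-3-en-2-ol (present as its alkoxide) | C=CC(O)(CCl)c1ccc(CO[Si](C(C)C)(C(C)C)C(C)C)cc1O[Si](C(C)C)(C(C)C)C(C)C | intermediate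
9 | racemic 2-[2-(triisopropylsilyloxy)-4-(triisopropylsilyloxymethyl)phenyl]-2-vinyloxirane | C=CC1(c2ccc(CO[Si](C(C)C)(C(C)C)C(C)C)cc2O[Si](C(C)C)(C(C)C)C(C)C)CO1 | intermediate
10 | racemic 4-[2-(triisopropylsilyloxy)-4-(triisopropylsilyloxymethyl)phenyl]-4-vinyl-1,3-dioxolan-2-one | C=CC1(c2ccc(CO[Si](C(C)C)(C(C)C)C(C)C)cc2O[Si](C(C)C)(C(C)C)C(C)C)COC(=O)O1 | intermediate
11 | (2S)-2-[2-(triisopropylsilyloxy)-4-(triisopropylsilyloxymethyl)phenyl]but-3-ene-1,2-diol | C=C[C@](O)(c1ccc(CO[Si](C(C)C)(C(C)C)C(C)C)cc1O[Si](C(C)C)(C(C)C)C(C)C)CO | intermediate
12 | (2S)-2-hydroxy-2-[2-(triisopropylsilyloxy)-4-(triisopropylsilyloxymethyl)phenyl]but-3-en-1-yl 4-methylbenzenesulfonate | C=C[C@](O)(c1ccc(CO[Si](C(C)C)(C(C)C)C(C)C)cc1O[Si](C(C)C)(C(C)C)C(C)C)COS(=O)(=O)c1ccc(C)cc1 | intermediate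
13 | (2S)-2-[2-(triisopropylsilyloxy)-4-(triisopropylsilyloxymethyl)phenyl]-2-vinyloxirane | C=C[C@]1(c2ccc(CO[Si](C(C)C)(C(C)C)C(C)C)cc2O[Si](C(C)C)(C(C)C)C(C)C)CO1 | intermediate
14 | (2S)-2-[2-(triisopropylsilyloxy)-4-(triisopropylsilyloxymethyl)phenyl]oxirane-2-carbaldehyde | O=C[C@]1(c2ccc(CO[Si](C(C)C)(C(C)C)C(C)C)cc2O[Si](C(C)C)(C(C)C)C(C)C)CO1 | intermediate
15 | [(2R)-2-[2-(triisopropylsilyloxy)-4-(triisopropylsilyloxymethyl)phenyl]oxiran-2-yl]methanol | OC[C@]1(c2ccc(CO[Si](C(C)C)(C(C)C)C(C)C)cc2O[Si](C(C)C)(C(C)C)C(C)C)CO1 | intermediate
16 | [(2S)-2-[2-(triisopropylsilyloxy)-4-(triisopropylsilyloxymethyl)phenyl]oxiran-2-yl]methyl acetate | CC(=O)OC[C@]1(c2ccc(CO[Si](C(C)C)(C(C)C)C(C)C)cc2O[Si](C(C)C)(C(C)C)C(C)C)CO1 | intermediate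
17 | [(2S)-2-[2-(2-methylpropanoyloxy)-4-(2-methylpropanoyloxymethyl)phenyl]oxiran-2-yl]methyl acetate | CC(=O)OC[C@]1(c2ccc(COC(=O)C(C)C)cc2OC(=O)C(C)C)CO1 | target

## Step count and least certain steps

Total step count: 10. Longest linear sequence: 10 steps (1 to 17).

Step 6 (key step). What may go wrong: loss of branched selectivity or of facial selectivity, or sluggish ionisation, because the triisopropylsilyloxy group ortho to the reacting terminus crowds both the π-allyl complex and the approach of water; a slow capture also gives the uncatalysed, racemic ionisation of the tertiary benzylic carbonate more time. Fallback, from 3 to 15: Grignard reagent 5, made from 3 as in step 3, is added across prop-2-yn-1-ol (taken as its chloromagnesium alkoxide) under catalysis by CuI (monovalent copper) to give 2-[2-(triisopropylsilyloxy)-4-(triisopropylsilyloxymethyl)phenyl]prop-2-en-1-ol F1. Sharpless epoxidation of F1 with Ti(OiPr)4, D-(−)-diethyl tartrate and tert-butyl hydroperoxide over 4 Å molecular sieves in CH2Cl2 at −20 °C then gives 15; D-(−)-tartrate is the antipode that the empirical facial rule for 2-substituted allylic alcohols assigns to the R epoxy alcohol. This is shorter, but it exposes the electron-rich tertiary benzylic oxirane to a titanium Lewis acid, which is why it is held in reserve.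

Step 10. What may go wrong: slow cleavage of the benzylic triisopropylsilyl ether prolongs contact of the acetate and the oxirane with fluoride and carboxylate, so acyl exchange at the acetate or ring opening can compete; fluoride is also partly diverted into acyl fluoride. Fallback, from 16 to 17, separating the two events: Bu4NF buffered with one equivalent of acetic acid in THF removes both silyl groups without generating phenoxide and gives [(2S)-2-[2-hydroxy-4-(hydroxymethyl)phenyl]oxiran-2-yl]methyl acetate F2, which is acylated at once with 2-methylpropanoic anhydride, Et3N and catalytic DMAP in CH2Cl2 at 0 °C to give 17.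

Step 8. What may go wrong: over-oxidation of the electron-rich arene by ozone, or acid-promoted opening of the allylic, benzylic oxirane by peroxidic by-products before reduction. Fallback, from 13 to 15: catalytic OsO4 with N-methylmorpholine N-oxide in aqueous acetone dihydroxylates the vinyl group to (1RS)-1-[(2S)-2-Ar-oxiran-2-yl]ethane-1,2-diol F3 (the new carbinol centre is immaterial). NaIO4 in NaHCO3-buffered aqueous THF cleaves F3 to 14, and NaBH4 reduces 14 to 15.

Step 5. What may go wrong: isomerisation of the vinyl oxirane by zerovalent palladium (hydride shift to an unsaturated carbonyl compound, or diene formation) if CO2 capture by the hindered tertiary alkoxide is slow. Fallback, from 6 to 10, bypassing 9: CsOAc in DMF displaces chloride to give 2-oxo-2-Ar-ethyl acetate F4. An excess of 7 adds to the ketone and strips the acetate to give racemic 2-Ar-but-3-ene-1,2-diol F5. 1,1'-Carbonyldiimidazole in CH2Cl2 closes the cyclic carbonate to give 10.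

## Further compounds

F1 | step 6 | 2-[2-(triisopropylsilyloxy)-4-(triisopropylsilyloxymethyl)phenyl]prop-2-en-1-ol | C=C(CO)c1ccc(CO[Si](C(C)C)(C(C)C)C(C)C)cc1O[Si](C(C)C)(C(C)C)C(C)C
F2 | step 10 | [(2S)-2-[2-hydroxy-4-(hydroxymethyl)phenyl]oxiran-2-yl]methyl acetate | CC(=O)OC[C@]1(c2ccc(CO)cc2O)CO1
F3 | step 8 | (1RS)-1-[(2S)-2-[2-(triisopropylsilyloxy)-4-(triisopropylsilyloxymethyl)phenyl]oxiran-2-yl]ethane-1,2-diol | OCC(O)[C@]1(c2ccc(CO[Si](C(C)C)(C(C)C)C(C)C)cc2O[Si](C(C)C)(C(C)C)C(C)C)CO1
F4 | step 5 | 2-oxo-2-[2-(triisopropylsilyloxy)-4-(triisopropylsilyloxymethyl)phenyl]ethyl acetate | CC(=O)OCC(=O)c1ccc(CO[Si](C(C)C)(C(C)C)C(C)C)cc1O[Si](C(C)C)(C(C)C)C(C)C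
F5 | step 5 | racemic 2-[2-(triisopropylsilyloxy)-4-(triisopropylsilyloxymethyl)phenyl]but-3-ene-1,2-diol | C=CC(O)(CO)c1ccc(CO[Si](C(C)C)(C(C)C)C(C)C)cc1O[Si](C(C)C)(C(C)C)C(C)C
A1 | alternative 1 | 2-(4-methoxybenzyloxy)-1-[2-(tert-butyldimethylsilyloxy)-4-(tert-butyldimethylsilyloxymethyl)phenyl]ethan-1-one | COc1ccc(COCC(=O)c2ccc(CO[Si](C)(C)C(C)(C)C)cc2O[Si](C)(C)C(C)(C)C)cc1
A2 | alternative 1 | dimethyloxosulfonium methylide | C[S+](C)(=O)[CH2-]
A3 | alternative 1 | (2S)-2-[2-(tert-butyldimethylsilyloxy)-4-(tert-butyldimethylsilyloxymethyl)phenyl]-2-[(4-methoxybenzyloxy)methyl]oxirane | COc1ccc(COC[C@]2(c3ccc(CO[Si](C)(C)C(C)(C)C)cc3O[Si](C)(C)C(C)(C)C)CO2)cc1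
A4 | alternative 2 | [2-(triisopropylsilyloxy)-4-(triisopropylsilyloxymethyl)phenyl]boronic acid | OB(O)c1ccc(CO[Si](C(C)C)(C(C)C)C(C)C)cc1O[Si](C(C)C)(C(C)C)C(C)C
A5 | alternative 2 | ethyl 3-(4-methoxybenzyloxy)-2-oxopropanoate | CCOC(=O)C(=O)COCc1ccc(OC)cc1
A6 | alternative 2 | ethyl (2R)-2-hydroxy-3-(4-methoxybenzyloxy)-2-[2-(triisopropylsilyloxy)-4-(triisopropylsilyloxymethyl)phenyl]propanoate | COc1ccc(COC[C@](O)(c2ccc(CO[Si](C(C)C)(C(C)C)C(C)C)cc2O[Si](C(C)C)(C(C)C)C(C)C)C(=O)OCC)cc1
A7 | alternative 3 | 3-[2-(2-methylpropanoyloxy)-4-(2-methylpropanoyloxymethyl)phenyl]-3-(trimethylsilyloxy)oxetane | CC(C)C(=O)OCc1ccc(C2(O[Si](C)(C)C)COC2)c(OC(=O)C(C)C)c1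
A8 | alternative 3 | bromotrimethylsilane | C[Si](C)(C)Br
A9 | alternative 3 | (2R)-1-bromo-2-[2-(2-methylpropanoyloxy)-4-(2-methylpropanoyloxymethyl)phenyl]-2,3-bis(trimethylsilyloxy)propane | C[Si](C)(C)OC[C@](O[Si](C)(C)C)(c1ccc(COC(=O)C(C)C)cc1OC(=O)C(C)C)CBr
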